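Both diaryl ether bonds are cut at carbons that sit between two hydroxyls: B1 of the central ring B (flanked by B2-OH and B6-OH) and C1 of the trihydroxylated ring C (flanked by C2-OH and C6-OH). These four hydroxyls are carried as formyl groups, which first activate B1–F and C1–F toward phenoxide displacement and are then turned, in a single fourfold Baeyer–Villiger oxidation, into four aryl formates (new B2–O, B6–O, C2–O and C6–O bonds). The precursor is a tribenzylated triaryl bis-ether tetraaldehyde, built from one 2-fluoro-5-hydroxyisophthalaldehyde unit used twice and 3,5-bis(benzyloxy)phenol.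

Key step: step 9

Remark: ring A is the terminal 3,5-dioxygenated ring, ring B the central ring (B1 bears the ether to ring A, B4 the ether to ring C) and ring C the terminal 2,4,6-trioxygenated ring (C1 bears the ether oxygen); the target has no stereocentre. Both starting phenols 1 and 8 are assumed to be purchasable.

Step 1
Reactants: 1 4-fluoro-3,5-dimethylphenol
Product: 2 4-fluoro-3,5-dimethylphenyl acetate
Conditions: Ac2O, Et3N, DMAP (cat.), CH2Cl2, 0 °C to rt
Reagents that add atoms: acetic anhydride, CC(=O)OC(C)=O
Why: DMAP-catalysed O-acylation (nucleophilic acyl substitution) masks the phenol as an electron-poorer acetate, so that the ring should resist electrophilic bromination and oxidation in the next step.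

Step 2
Reactants: 2 4-fluoro-3,5-dimethylphenyl acetate
Product: 3 3,5-bis(dibromomethyl)-4-fluorophenyl acetate
Conditions: NBS (4.6 equiv), AIBN (cat.), PhCF3, reflux, visible light
Reagents that add atoms: N-bromosuccinimide, O=C1CCC(=O)N1Br
Why: Wohl–Ziegler radical bromination should take each benzylic methyl to the CHBr2 stage, where crowding stops a third bromination, while the acetate and the fluorine keep the ring inert to electrophilic bromine.

Step 3
Reactants: 3 3,5-bis(dibromomethyl)-4-fluorophenyl acetate
Product: 5 2-fluoro-5-hydroxybenzene-1,3-dicarbaldehyde, via 4-fluoro-3,5-diformylphenyl acetate 4 (not isolated)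
Conditions: AgNO3 (4.4 equiv), 1,4-dioxane/H2O, 80 °C; filter; then 2 M aq. HCl, 70 °C
Reagents that add atoms: water, O
Why: Silver-assisted SN1-type hydrolysis of the two geminal dibromides gives the aldehydes and the acid stage then hydrolyses the aryl acetate, the medium staying acidic throughout so that the now activated C–F bond never meets a strong nucleophile.

Step 4
Reactants: 5 2-fluoro-5-hydroxybenzene-1,3-dicarbaldehyde
Product: 6 5-(benzyloxy)-2-fluorobenzene-1,3-dicarbaldehyde
Conditions: BnBr (1.5 equiv), K2CO3, acetone, rt
Reagents that add atoms: benzyl bromide, BrCc1ccccc1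
Why: Williamson etherification, in which SN2 benzylation of the acidic phenol by excess bromide should outrun attack of its weakly nucleophilic phenoxide on a fluoroarene at room temperature in acetone.

Step 5
Reactants: 5 2-fluoro-5-hydroxybenzene-1,3-dicarbaldehyde
Product: 7 5-(allyloxy)-2-fluorobenzene-1,3-dicarbaldehyde
Conditions: allyl bromide (1.5 equiv), K2CO3, acetone, rt
Reagents that add atoms: allyl bromide, C=CCBr
Why: Williamson etherification installs a temporary allyl group that survives carbonate in DMF and can later be removed under neutral palladium catalysis without touching benzyl ethers or aldehydes.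

Step 6
Reactants: 7 5-(allyloxy)-2-fluorobenzene-1,3-dicarbaldehyde; 8 3,5-bis(benzyloxy)phenol
Product: 9 5-(allyloxy)-2-[3,5-bis(benzyloxy)phenoxy]benzene-1,3-dicarbaldehyde
Conditions: K2CO3 (1.5 equiv), DMF, rt to 50 °C
Reagents that add atoms: none
Why: Nucleophilic aromatic substitution by addition–elimination, in which the electron-rich phenoxide of 8 adds at B1, the Meisenheimer adduct is stabilised by both ortho formyl groups and fluoride leaves, O-arylation being the normal course for phenoxides with activated fluoroarenes.

Step 7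
Reactants: 9 5-(allyloxy)-2-[3,5-bis(benzyloxy)phenoxy]benzene-1,3-dicarbaldehyde
Product: 10 2-[3,5-bis(benzyloxy)phenoxy]-5-hydroxybenzene-1,3-dicarbaldehyde
Conditions: Pd(PPh3)4 (5 mol %), p-TolSO2Na (1.3 equiv), THF/MeOH, rt; dilute HCl work-up
Reagents that add atoms: none
Why: Tsuji–Trost-type deallylation, in which zerovalent palladium ionises the allyl ether of the acidic phenol to a π-allyl complex that the sulfinate captures irreversibly as a sulfone, a non-basic, amine-free scavenger that should leave the aldehydes, the activated diaryl ether and the benzyl ethers alone.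

Step 8
Reactants: 10 2-[3,5-bis(benzyloxy)phenoxy]-5-hydroxybenzene-1,3-dicarbaldehyde; 6 5-(benzyloxy)-2-fluorobenzene-1,3-dicarbaldehyde (1.1 equiv)
Product: 11 5-(benzyloxy)-2-[4-[3,5-bis(benzyloxy)phenoxy]-3,5-diformylphenoxy]benzene-1,3-dicarbaldehyde
Conditions: Cs2CO3 (1.3 equiv), DMF, 50–60 °C
Reagents that add atoms: none
Why: Second nucleophilic aromatic substitution, in which the phenoxide of 10 adds at C1 of 6 (activated by two ortho formyl groups) and fluoride, a far better leaving group than aryloxide in addition-controlled substitution, is expelled, so the ether already present at B1 should not exchange.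

Step 9
Reactants: 11 5-(benzyloxy)-2-[4-[3,5-bis(benzyloxy)phenoxy]-3,5-diformylphenoxy]benzene-1,3-dicarbaldehyde
Product: 12 5-(benzyloxy)-2-[4-[3,5-bis(benzyloxy)phenoxy]-3,5-bis(formyloxy)phenoxy]-1,3-phenylene diformate (the tetraformate)
Conditions: mCPBA (8 equiv), CH2Cl2, 0 °C to rt; Na2S2O3 then cold NaHCO3 wash; crude 12 carried on
Reagents that add atoms: meta-chloroperbenzoic acid (mCPBA), OOC(=O)c1cccc(Cl)c1
Why: Baeyer–Villiger oxidation in its Dakin-type form for aryl aldehydes: the peracid adds to each formyl carbon to give a Criegee adduct, and the ring carbon (B2, B6, C2, C6) migrates from carbon to oxygen as 3-chlorobenzoate departs, leaving an aryl formate. The closest known reaction is the mCPBA conversion of ortho-aryloxy- and ortho-alkoxybenzaldehydes into aryl formates, a routine entry to phenols in diaryl ether chemistry; here it is applied four times in one molecule. No ring is closed and no stereocentre is created. The selectivity required is aryl over hydride migration at every aldehyde, and it is secured by the ether oxygen at B1 or C1 that stands ortho to each formyl group and stabilises the electron-poor migrating carbon. Each formate formed exchanges a withdrawing formyl for a donating acyloxy group on its ring, so the second oxidation on each ring should be easier than the first. Anhydrous conditions at or below room temperature should keep the formates intact and spare the trioxygenated ring A from electrophilic hydroxylation; benzyl and diaryl ethers are inert to the peracid.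

Step 10
Reactants: 12 the tetraformate
Product: 13 5-(benzyloxy)-2-[4-[3,5-bis(benzyloxy)phenoxy]-3,5-dihydroxyphenoxy]benzene-1,3-diol
Conditions: K2CO3 (0.2 equiv), degassed MeOH/THF, 0 °C, Ar; dilute HCl quench
Reagents that add atoms: none
Why: Base-catalysed transesterification, in which the very labile aryl formates are cleaved by methoxide at 0 °C and leave as methyl formate, while benzyl and diaryl ethers are untouched and exclusion of air protects the electron-rich phenoxides.

Step 11
Reactants: 13 5-(benzyloxy)-2-[4-[3,5-bis(benzyloxy)phenoxy]-3,5-dihydroxyphenoxy]benzene-1,3-diol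
Product: 14 triphlorethol A, 2-[4-(3,5-dihydroxyphenoxy)-3,5-dihydroxyphenoxy]benzene-1,3,5-triol
Conditions: H2 (1 atm), Pd/C (10 %), EtOAc/MeOH, rt; filtration and concentration under Ar
Reagents that add atoms: none
Why: Heterogeneous hydrogenolysis of the three benzyl aryl ethers over palladium should release toluene and the free polyphenol under neutral conditions that do not affect diaryl ethers.

Compound list (no compound has a stereocentre)
1 | 4-fluoro-3,5-dimethylphenol | Cc1cc(O)cc(C)c1F | starting material
2 | 4-fluoro-3,5-dimethylphenyl acetate | CC(=O)Oc1cc(C)c(F)c(C)c1 | intermediate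
3 | 3,5-bis(dibromomethyl)-4-fluorophenyl acetate | CC(=O)Oc1cc(C(Br)Br)c(F)c(C(Br)Br)c1 | intermediate
4 | 4-fluoro-3,5-diformylphenyl acetate (not isolated) | CC(=O)Oc1cc(C=O)c(F)c(C=O)c1 | intermediate
5 | 2-fluoro-5-hydroxybenzene-1,3-dicarbaldehyde | O=Cc1cc(O)cc(C=O)c1F | intermediate
6 | 5-(benzyloxy)-2-fluorobenzene-1,3-dicarbaldehyde | O=Cc1cc(OCc2ccccc2)cc(C=O)c1F | intermediate
7 | 5-(allyloxy)-2-fluorobenzene-1,3-dicarbaldehyde | C=CCOc1cc(C=O)c(F)c(C=O)c1 | intermediate
8 | 3,5-bis(benzyloxy)phenol | Oc1cc(OCc2ccccc2)cc(OCc2ccccc2)c1 | starting material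
9 | 5-(allyloxy)-2-[3,5-bis(benzyloxy)phenoxy]benzene-1,3-dicarbaldehyde | C=CCOc1cc(C=O)c(Oc2cc(OCc3ccccc3)cc(OCc3ccccc3)c2)c(C=O)c1 | intermediate
10 | 2-[3,5-bis(benzyloxy)phenoxy]-5-hydroxybenzene-1,3-dicarbaldehyde | O=Cc1cc(O)cc(C=O)c1Oc1cc(OCc2ccccc2)cc(OCc2ccccc2)c1 | intermediate
11 | 5-(benzyloxy)-2-[4-[3,5-bis(benzyloxy)phenoxy]-3,5-diformylphenoxy]benzene-1,3-dicarbaldehyde | O=Cc1cc(OCc2ccccc2)cc(C=O)c1Oc1cc(C=O)c(Oc2cc(OCc3ccccc3)cc(OCc3ccccc3)c2)c(C=O)c1 | intermediate
12 | 5-(benzyloxy)-2-[4-[3,5-bis(benzyloxy)phenoxy]-3,5-bis(formyloxy)phenoxy]-1,3-phenylene diformate | O=COc1cc(OCc2ccccc2)cc(OC=O)c1Oc1cc(OC=O)c(Oc2cc(OCc3ccccc3)cc(OCc3ccccc3)c2)c(OC=O)c1 | intermediate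
13 | 5-(benzyloxy)-2-[4-[3,5-bis(benzyloxy)phenoxy]-3,5-dihydroxyphenoxy]benzene-1,3-diol | Oc1cc(OCc2ccccc2)cc(O)c1Oc1cc(O)c(Oc2cc(OCc3ccccc3)cc(OCc3ccccc3)c2)c(O)c1 | intermediate
14 | triphlorethol A | Oc1cc(O)cc(Oc2c(O)cc(Oc3c(O)cc(O)cc3O)cc2O)c1 | target

Total step count: 11. Longest linear sequence: 10 steps (1 → 2 → 3 → 5 → 7 → 9 → 10 → 11 → 12 → 13 → 14; step 4 is the side branch to 6).

Steps most likely to fail

1. Step 9. Hydride migration may compete with aryl migration in one or more Criegee adducts and give carboxylic acids. The doubly ortho-substituted rings B and C are twisted relative to the ether oxygen, and the first oxidation on each ring must proceed while a second formyl group still deactivates it. Stalling short of fourfold conversion and peracid hydroxylation of ring A are further possibilities. The fallback sets out from 11 and removes the migrating hydrogen. Excess MeMgBr in THF at −78 °C should give the tetrakis(1-hydroxyethyl) tetrol F1 as a mixture of diastereomers. Dess–Martin periodinane in CH2Cl2 should oxidise it to the tetraacetyl triaryl bis-ether F2. Baeyer–Villiger oxidation of these aryl methyl ketones (mCPBA, TFA, CH2Cl2), in which aryl migrates in preference to methyl, should give the tetraacetate F3. Methanolysis (K2CO3, MeOH, 0 °C, Ar) returns to the route at 13.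

2. Step 8. The phenoxide of 10 carries two formyl groups and is a weak nucleophile. At the temperature it may need, aryloxide exchange at the activated ether carbon B1 could scramble the diaryl ethers, and the aldehydes could degrade under base. The fallback sets out from 10 and switches off the formyl groups of the nucleophile. HC(OMe)3 with PPTS (cat.) in MeOH at rt should give 4-[3,5-bis(benzyloxy)phenoxy]-3,5-bis(dimethoxymethyl)phenol F4. Its electron-rich phenoxide, no longer activated at B1, should displace fluoride from 6 (Cs2CO3, DMF, rt) to give the bis(dimethyl acetal) dialdehyde F5. Hydrolysis with 1 M HCl in THF returns to the route at 11.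

3. Step 2. The bromination may stop at uneven depth, giving tri- to pentabromide mixtures, and some ring bromination may occur, so that no single tetrabromide is obtained. The fallback sets out from 2 and goes through the alcohol oxidation level. NBS (2.1 equiv) with AIBN, followed by diethyl phosphite and iPr2NEt to reduce over-brominated material back, should give 3,5-bis(bromomethyl)-4-fluorophenyl acetate F6. CaCO3 in refluxing 1,4-dioxane/H2O should hydrolyse both benzylic bromides and the acetate, the fluoride not yet being activated, to give 4-fluoro-3,5-bis(hydroxymethyl)phenol F7. Activated MnO2 in acetone should oxidise the two benzylic alcohols selectively and return to the route at 5.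

Further compounds
F1 | step 9 | 1,1',1'',1'''-tetrakis(hydroxyethyl) analogue of 11: 5-(benzyloxy)-2-[4-[3,5-bis(benzyloxy)phenoxy]-3,5-bis(1-hydroxyethyl)phenoxy]-1,3-bis(1-hydroxyethyl)benzene, mixture of diastereomers | CC(O)c1cc(OCc2ccccc2)cc(C(C)O)c1Oc1cc(C(C)O)c(Oc2cc(OCc3ccccc3)cc(OCc3ccccc3)c2)c(C(C)O)c1
F2 | step 9 | 1,3-diacetyl-5-(benzyloxy)-2-[3,5-diacetyl-4-[3,5-bis(benzyloxy)phenoxy]phenoxy]benzene | CC(=O)c1cc(OCc2ccccc2)cc(C(C)=O)c1Oc1cc(C(C)=O)c(Oc2cc(OCc3ccccc3)cc(OCc3ccccc3)c2)c(C(C)=O)c1
F3 | step 9 | tetraacetate of 13 | CC(=O)Oc1cc(OCc2ccccc2)cc(OC(C)=O)c1Oc1cc(OC(C)=O)c(Oc2cc(OCc3ccccc3)cc(OCc3ccccc3)c2)c(OC(C)=O)c1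
F4 | step 8 | 4-[3,5-bis(benzyloxy)phenoxy]-3,5-bis(dimethoxymethyl)phenol | COC(OC)c1cc(O)cc(C(OC)OC)c1Oc1cc(OCc2ccccc2)cc(OCc2ccccc2)c1
F5 | step 8 | 5-(benzyloxy)-2-[4-[3,5-bis(benzyloxy)phenoxy]-3,5-bis(dimethoxymethyl)phenoxy]benzene-1,3-dicarbaldehyde | O=Cc1cc(OCc2ccccc2)cc(C=O)c1Oc1cc(C(OC)OC)c(Oc2cc(OCc3ccccc3)cc(OCc3ccccc3)c2)c(C(OC)OC)c1
F6 | step 2 | 3,5-bis(bromomethyl)-4-fluorophenyl acetate | CC(=O)Oc1cc(CBr)c(F)c(CBr)c1
F7 | step 2 | 4-fluoro-3,5-bis(hydroxymethyl)phenol | OCc1cc(O)cc(CO)c1F
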